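## Retrosynthetic overview

1. C6–OMe: the target comes from a (5R,6R)-α,β-epoxy ketone by acid-mediated anti methanolysis at C6 (inversion).
2. Both C–O stereocentres: the epoxide comes from a flat dienyl aza-indenone by catalytic asymmetric nucleophilic epoxidation (key step).
3. Side chain: the dienyl aza-indenone comes from a 3-chloro aza-indenone and a (1E,3E,5S)-dienyl boronate (Suzuki). The boronate comes from (S)-2-methylbutan-1-ol by oxidation/Wittig and boron-Wittig.
4. Carbocycle: the chloro aza-indenone comes from dehydrogenation of a keto ester made by Parham cyclisation of a pyridyl succinate. The succinate comes from 5-bromo-2-chloro-4-methylpyridine, dimethyl carbonate and methyl 2-bromopropanoate.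
5. Ring order: the pyridine is bought; the cyclopentenone ring is closed second (Parham); the oxirane is formed third and opened in the last step.

Assumption: positions are numbered as in cyclopenta[c]pyridine (N2, dienyl at C3, C5 = C(OH)CO2Me, C6 = C(OMe)Me, C7 = ketone). CIP analysis of the given SMILES gives (5R,6S) with 5-OH and 6-OMe trans, and a (1E,3E,5S) side chain.

## Route

Step 1
Reactants: 1 (S)-2-methylbutan-1-ol; 2 2-(triphenylphosphoranylidene)propanal
Product: 4 (2E,4S)-2,4-dimethylhex-2-enal, via (S)-2-methylbutanal 3 (not isolated)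
Conditions: TEMPO (10 mol %), PhI(OAc)2 (1.1 equiv), CH2Cl2, 0 °C → rt; then 2 (1.2 equiv), toluene, 80 °C (sealed tube)
Reagents that add atoms: none
Why: TEMPO/PhI(OAc)2 oxidation gives the configurationally labile α-branched aldehyde under non-basic conditions and it is trapped in the same flask by the stabilised formyl ylide in an E-selective Wittig reaction, so the (S)-centre from the chiral pool is carried through.

Step 2
Reactants: 4 (2E,4S)-2,4-dimethylhex-2-enal; 5 bis[(pinacolato)boryl]methane
Product: 6 2-[(1E,3E,5S)-3,5-dimethylhepta-1,3-dien-1-yl]-4,4,5,5-tetramethyl-1,3,2-dioxaborolane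
Conditions: 5 (1.2 equiv), LiTMP (1.2 equiv, from 2,2,6,6-tetramethylpiperidine and n-BuLi), THF, 0 °C; then 4, −78 °C → rt; H2O
Reagents that add atoms: none
Why: Boron–Wittig olefination, in which the lithiated gem-diboronate adds 1,2 to the enal and syn B–O elimination gives the (E)-alkenyl boronate, so the (1E,3E)-dienyl boronate forms without touching the allylic stereocentre.

Step 3
Reactants: 7 5-bromo-2-chloro-4-methylpyridine; 8 dimethyl carbonate; 9 methyl 2-bromopropanoate (racemic)
Product: 11 dimethyl 2-(5-bromo-2-chloropyridin-4-yl)-3-methylbutanedioate (racemic mixture of diastereomers), via methyl (5-bromo-2-chloropyridin-4-yl)acetate 10 (not isolated)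
Conditions: NaHMDS (2.1 equiv), 8 (1.2 equiv), THF, −78 → 0 °C; then 9 (1.5 equiv), 0 °C → rt; aq NH4Cl
Reagents that add atoms: none
Why: Lateral deprotonation of the γ-picoline methyl group and Claisen-type C-acylation by dimethyl carbonate is driven by formation of the stabilised pyridylacetate enolate, which is then C-alkylated (SN2) by the α-bromo ester; the two new stereocentres do not matter because both are erased in step 5.

Step 4
Reactants: 11 dimethyl 2-(5-bromo-2-chloropyridin-4-yl)-3-methylbutanedioate
Product: 12 methyl 3-chloro-6-methyl-7-oxo-6,7-dihydro-5H-cyclopenta[c]pyridine-5-carboxylate (racemic cis/trans mixture)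
Conditions: NaH (1.05 equiv), THF, 0 °C; then n-BuLi (1.05 equiv), −95 → −40 °C; aq NH4Cl
Reagents that add atoms: none
Why: Parham cyclisation, in which NaH first masks the acidic pyridylacetate C–H as its enolate (also protecting the neighbouring ester), Br/Li exchange at −95 °C outruns carbonyl addition, and the 3-pyridyllithium acylates the remaining ester (5-exo-trig) to close the cyclopentanone ring; the product stays as a vinylogous enolate and is not attacked further.

Step 5
Reactants: 12 methyl 3-chloro-6-methyl-7-oxo-6,7-dihydro-5H-cyclopenta[c]pyridine-5-carboxylate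
Product: 14 methyl 3-chloro-6-methyl-7-oxo-7H-cyclopenta[c]pyridine-5-carboxylate, via 5-iodo keto ester 13 (not isolated)
Conditions: I2 (1.1 equiv), DBU (2.5 equiv), CH2Cl2, 0 °C → rt
Reagents that add atoms: none
Why: α-Iodination of the most acidic (pyridyl/ester-flanked) C5–H followed by DBU-promoted dehydroiodination (E1cB through the C7 ketone enolate) gives the tetrasubstituted ene-dicarbonyl and removes both racemic stereocentres.

Step 6
Reactants: 14 methyl 3-chloro-6-methyl-7-oxo-7H-cyclopenta[c]pyridine-5-carboxylate; 6 2-[(1E,3E,5S)-3,5-dimethylhepta-1,3-dien-1-yl]-4,4,5,5-tetramethyl-1,3,2-dioxaborolane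
Product: 15 methyl 3-[(1E,3E,5S)-3,5-dimethylhepta-1,3-dien-1-yl]-6-methyl-7-oxo-7H-cyclopenta[c]pyridine-5-carboxylate
Conditions: Pd(dppf)Cl2 (5 mol %), CsF (3 equiv), 1,4-dioxane, 80 °C
Reagents that add atoms: none
Why: Suzuki–Miyaura coupling, in which the C–Cl bond α to the ring nitrogen and para to the acyl group undergoes easy oxidative addition, anhydrous fluoride activation of the boronate avoids hydroxide addition to the electrophilic aza-indenone, and alkene geometry is retained.

Step 7
Reactants: 15 methyl 3-[(1E,3E,5S)-3,5-dimethylhepta-1,3-dien-1-yl]-6-methyl-7-oxo-7H-cyclopenta[c]pyridine-5-carboxylate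
Product: 16 methyl (5R,6R)-3-[(1E,3E,5S)-3,5-dimethylhepta-1,3-dien-1-yl]-5,6-epoxy-6-methyl-7-oxo-6,7-dihydro-5H-cyclopenta[c]pyridine-5-carboxylate
Conditions: N-(9-anthracenylmethyl)cinchonidinium or N-(9-anthracenylmethyl)cinchoninium chloride (10 mol %, pseudoenantiomer chosen for 5R,6R), cumene hydroperoxide (1.5 equiv), Cs2CO3 (20 mol %), toluene, −20 °C
Reagents that add atoms: cumene hydroperoxide, CC(C)(OO)c1ccccc1
Why: Proposed new method: catalytic asymmetric Weitz–Scheffer epoxidation of a tetrasubstituted cyclic ene-1,4-dicarbonyl (a 2,3-disubstituted aza-indenone), a substrate class on which it has not been shown; the cumylperoxide anion, ion-paired with the chiral ammonium cation whose free C9–OH hydrogen-bonds the C7 ketone while the anthracenyl wall stacks on the flat bicycle, adds to C6 (β to the ester) on one face to give the pyridyl/ester-stabilised C5 carbanion, which closes on the O–O bond (3-exo-tet) so that both C–O bonds and both stereocentres (5R,6R) are fixed in one catalyst-controlled event, while the electron-rich diene is inert to the nucleophilic oxidant; the closest known reaction type is cinchona phase-transfer-catalysed hydroperoxide epoxidation of chalcones and 2-substituted 1,4-naphthoquinones; the sense of induction must be established on the first run.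

Step 8
Reactants: 16 methyl (5R,6R)-3-[(1E,3E,5S)-3,5-dimethylhepta-1,3-dien-1-yl]-5,6-epoxy-6-methyl-7-oxo-6,7-dihydro-5H-cyclopenta[c]pyridine-5-carboxylate
Product: 17 methyl (5R,6S)-3-[(1E,3E,5S)-3,5-dimethylhepta-1,3-dien-1-yl]-5-hydroxy-6-methoxy-6-methyl-7-oxo-6,7-dihydro-5H-cyclopenta[c]pyridine-5-carboxylate
Conditions: CSA (1.2 equiv), MeOH, 25 °C
Reagents that add atoms: methanol, CO
Why: Acid-mediated epoxide methanolysis (borderline SN2), in which the protonated pyridine and the ester prevent C5 from taking positive charge, so methanol attacks the less hindered methyl-bearing C6 (its C–O bond aligned with the C7 carbonyl π*) from the face opposite the epoxide oxygen; inversion at C6 sets 6S with OMe trans to the retained (5R)-OH.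

## Compound list

1 | (S)-2-methylbutan-1-ol | CC[C@H](C)CO | starting material
2 | 2-(triphenylphosphoranylidene)propanal | CC(C=O)=P(c1ccccc1)(c1ccccc1)c1ccccc1 | starting material
3 | (S)-2-methylbutanal | CC[C@H](C)C=O | intermediate
4 | (2E,4S)-2,4-dimethylhex-2-enal | CC[C@H](C)/C=C(C)/C=O | intermediate
5 | bis[(pinacolato)boryl]methane | CC1(C)OB(CB2OC(C)(C)C(C)(C)O2)OC1(C)C | starting material
6 | 2-[(1E,3E,5S)-3,5-dimethylhepta-1,3-dien-1-yl]-4,4,5,5-tetramethyl-1,3,2-dioxaborolane | CC[C@H](C)/C=C(C)/C=C/B1OC(C)(C)C(C)(C)O1 | intermediate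
7 | 5-bromo-2-chloro-4-methylpyridine | Cc1cc(Cl)ncc1Br | starting material
8 | dimethyl carbonate | COC(=O)OC | starting material
9 | methyl 2-bromopropanoate (racemic) | CC(Br)C(=O)OC | starting material
10 | methyl (5-bromo-2-chloropyridin-4-yl)acetate (present as its sodium enolate) | COC(=O)Cc1cc(Cl)ncc1Br | intermediate
11 | dimethyl 2-(5-bromo-2-chloropyridin-4-yl)-3-methylbutanedioate (racemic mixture of diastereomers) | COC(=O)C(C)C(C(=O)OC)c1cc(Cl)ncc1Br | intermediate
12 | methyl 3-chloro-6-methyl-7-oxo-6,7-dihydro-5H-cyclopenta[c]pyridine-5-carboxylate (racemic cis/trans mixture) | COC(=O)C1C(C)C(=O)c2cnc(Cl)cc21 | intermediate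
13 | methyl 3-chloro-5-iodo-6-methyl-7-oxo-6,7-dihydro-5H-cyclopenta[c]pyridine-5-carboxylate (racemic) | COC(=O)C1(I)C(C)C(=O)c2cnc(Cl)cc21 | intermediate
14 | methyl 3-chloro-6-methyl-7-oxo-7H-cyclopenta[c]pyridine-5-carboxylate | COC(=O)C1=C(C)C(=O)c2cnc(Cl)cc21 | intermediate
15 | methyl 3-[(1E,3E,5S)-3,5-dimethylhepta-1,3-dien-1-yl]-6-methyl-7-oxo-7H-cyclopenta[c]pyridine-5-carboxylate | CC[C@H](C)/C=C(C)/C=C/c1cc2C(C(=O)OC)=C(C)C(=O)c2cn1 | intermediate
16 | methyl (5R,6R)-3-[(1E,3E,5S)-3,5-dimethylhepta-1,3-dien-1-yl]-5,6-epoxy-6-methyl-7-oxo-6,7-dihydro-5H-cyclopenta[c]pyridine-5-carboxylate | CC[C@H](C)/C=C(C)/C=C/c1cc2c(cn1)C(=O)[C@]3(C)O[C@]23C(=O)OC | intermediate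
17 | methyl (5R,6S)-3-[(1E,3E,5S)-3,5-dimethylhepta-1,3-dien-1-yl]-5-hydroxy-6-methoxy-6-methyl-7-oxo-6,7-dihydro-5H-cyclopenta[c]pyridine-5-carboxylate | CC[C@H](C)/C=C(C)/C=C/c1cc2c(cn1)C(=O)[C@@](C)(OC)[C@@]2(O)C(=O)OC | target

## Step count and risk

Total step count: 8 (steps 1–2 for the boronate, steps 3–5 for the chloro aza-indenone, steps 6–8 for coupling, epoxidation and methanolysis).
Longest linear sequence: 6 steps (steps 3–8, from 7).

The three steps most likely to fail:

Step 7 (proposed new asymmetric epoxidation). The catalyst may give low face selectivity on this flat tetrasubstituted acceptor. The fallback uses known chemistry and sets out from 15. Compound 15 is epoxidised without stereocontrol under ordinary Weitz–Scheffer conditions (t-BuOOH, DBU, CH2Cl2, 0 °C). This gives a roughly 1:1 mixture of 16 and its diastereomer methyl (5S,6S)-3-[(1E,3E,5S)-3,5-dimethylhepta-1,3-dien-1-yl]-5,6-epoxy-6-methyl-7-oxo-6,7-dihydro-5H-cyclopenta[c]pyridine-5-carboxylate F3. The two are separated by preparative HPLC on a chiral stationary phase, and the route is rejoined at 16.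

Step 8 (regiochemistry of the methanolysis). Methanol could open the epoxide at C5 instead of C6. The fallback sets out from 15 and comes back at 17; it fixes the regiochemistry by forming the two C–O bonds in the opposite order, at the cost of stereocontrol.
- Base-catalysed oxa-Michael addition of methanol (cat. NaOMe, MeOH, 0 °C) can only place OMe at C6, because that generates the pyridyl/ester-stabilised C5 carbanion. It gives methyl 3-[(1E,3E,5S)-3,5-dimethylhepta-1,3-dien-1-yl]-6-methoxy-6-methyl-7-oxo-6,7-dihydro-5H-cyclopenta[c]pyridine-5-carboxylate F4.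
- Deprotonation (KHMDS, THF, −78 °C) and enolate hydroxylation with 2-(phenylsulfonyl)-3-phenyloxaziridine then gives methyl 3-[(1E,3E,5S)-3,5-dimethylhepta-1,3-dien-1-yl]-5-hydroxy-6-methoxy-6-methyl-7-oxo-6,7-dihydro-5H-cyclopenta[c]pyridine-5-carboxylate as a C5/C6 stereoisomer mixture F5.
- Compound 17 is isolated from this mixture by silica chromatography (cis/trans) and chiral HPLC.

Step 4 (Parham cyclisation of an enolate-bearing substrate). The dianion may cyclise poorly, or butyllithium may attack an ester. The fallback sets out from 10, isolated by aqueous quench of step 3 before 9 is added, and comes back at 14, bypassing 11–13. It closes the ring by condensation instead of acylation.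
- Sonogashira coupling of 10 with propyne at the C–Br bond (Pd(PPh3)2Cl2, CuI, Et3N, THF, 50 °C) gives methyl 2-[2-chloro-5-(prop-1-yn-1-yl)pyridin-4-yl]acetate F1.
- Oxidation of the alkyne (cat. RuCl3, NaIO4, MeCN/H2O) gives methyl 2-[2-chloro-5-(2-oxopropanoyl)pyridin-4-yl]acetate F2.
- Intramolecular Knoevenagel condensation of the pyridylacetate CH2 onto the methyl ketone carbonyl (piperidinium acetate, toluene, 80 °C) gives 14 directly.

## Further compounds

F1 | step 4 | methyl 2-[2-chloro-5-(prop-1-yn-1-yl)pyridin-4-yl]acetate | CC#Cc1cnc(Cl)cc1CC(=O)OC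
F2 | step 4 | methyl 2-[2-chloro-5-(2-oxopropanoyl)pyridin-4-yl]acetate | CC(=O)C(=O)c1cnc(Cl)cc1CC(=O)OC
F3 | step 7 | methyl (5S,6S)-3-[(1E,3E,5S)-3,5-dimethylhepta-1,3-dien-1-yl]-5,6-epoxy-6-methyl-7-oxo-6,7-dihydro-5H-cyclopenta[c]pyridine-5-carboxylate | CC[C@H](C)/C=C(C)/C=C/c1cc2c(cn1)C(=O)[C@@]3(C)O[C@@]23C(=O)OC
F4 | step 8 | methyl 3-[(1E,3E,5S)-3,5-dimethylhepta-1,3-dien-1-yl]-6-methoxy-6-methyl-7-oxo-6,7-dihydro-5H-cyclopenta[c]pyridine-5-carboxylate (C5/C6 stereoisomer mixture) | CC[C@H](C)/C=C(C)/C=C/c1cc2c(cn1)C(=O)C(C)(OC)C2C(=O)OC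
F5 | step 8 | methyl 3-[(1E,3E,5S)-3,5-dimethylhepta-1,3-dien-1-yl]-5-hydroxy-6-methoxy-6-methyl-7-oxo-6,7-dihydro-5H-cyclopenta[c]pyridine-5-carboxylate (C5/C6 stereoisomer mixture) | CC[C@H](C)/C=C(C)/C=C/c1cc2c(cn1)C(=O)C(C)(OC)C2(O)C(=O)OC
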